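Take the teal run first: its double product stood at 32.4% after 12.0 min and had crept up to 57.2% by 60.0 min.

common to all: substrate 20 mM
- ochre: partner 14 mM; run made earlier
- teal: partner 89 mM; run made earlier
- Friday's: partner 22.0 mM; time 2.0 h
- Saturday's: partner 55.0 mM; time 2.0 h
- Sunday's: partner 140 mM; time 2.0 h

| ochre: time / min | ochre: double product / % | teal: time / min | teal: double product / % |
|---|---|---|---|
| 12.0 | 1.2 | 12.0 | 32.4 |
| 25.0 | 2.2 | 25.0 | 49.3 |
| 40.0 | 1.9 | 40.0 | 52.1 |
| 50.0 | 3.6 | 50.0 | 55.4 |
| 60.0 | 5.0 | 60.0 | 57.2 |

(each reading ± 1 percentage point)

- which of the two there is more of at the end, Friday's (side product / double product)
- which of the two there is more of at the end, Saturday's (side product / double product)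
- which of the two there is more of at the end, Sunday's (side product / double product)
- double product at the end, in percent of the substrate charged, Friday's
- double product at the end, in percent of the substrate charged, Saturday's
- double product at the end, in percent of the substrate charged, Sunday's

- a reading or a percentage of double product counts all its forms, free or not

The first readings of the two runs gave an apparent order in partner of about 1.78, a rough reading given the scatter. I therefore reckoned with two uptakes: substrate takes one partner to give an intermediate, which then either takes a second partner to give double product or is lost without partner.

I built a ladder from teal, taking the last reading as the plateau. On the lowest rung stood the first uptake, which I assumed to be quick, with no reading earlier than 12.0 min to test it. Next came the pseudo-first-order decay of the intermediate, which I read from teal as 0.0696 min⁻¹, a half-life of 9.95 min. The loss branch took the unconverted share of that rate, 0.0298 min⁻¹, a slower half-life of 23.3 min. Highest stood the asked 2.0 h, so with partner in excess I expected the final yield to equal the branching share.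

I reckoned teal's mean free partner at about 63.3 mM, which gave the crossing concentration, the free [partner] at which the intermediate branches equally to double product and to loss: 47.3 mM, a reading from teal. The yield share is then [partner]/([partner] + crossing).

Saturday's mean free partner of 30.7 mM gave me 39.4%, and Sunday's 113 mM gave 70.4%. For Friday's I reckoned a rough span for the yield, from 4.05% with the partner left after one equivalent to 31.7% with the partner as charged. The readings are of double product, so my choices assumed that the loss was one side product: side product ahead on Friday's and Saturday's, double product on Sunday's.

The forecast gave 10.5%, 41% and 77%, with side product, side product and double product ahead in turn, holding that “By 2 h the substrate is essentially consumed, so the yield equals the selectivity”, and it stood above my Sunday's figure.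

The flasks gave 9.50%, 40.4% and 70.4% of double product, with side product, double product and double product ahead in turn.

    partner + single product → double product (k = 0.710 M⁻¹ min⁻¹)
    substrate + partner → single product (k = 5.50 M⁻¹ min⁻¹)
    single product → side product (k = 0.0120 min⁻¹)
    crystals ⇌ double product, rate k4*(cs4 - [double product]) while solid is left; crystals form when [double product] > cs4 (solubility = 11.0 mM, k = 1.90 min⁻¹)
    single product → decomposed reagent (k = 0.0220 min⁻¹)

In Sunday's flask, half of the turnover from substrate + partner to single product up to the asked time was done by 0.940 min, and at 1.00 h double product stood at 70.3%, with 15.3% of the substrate charged as crystals counted in it, and single product at 0.154%. Sunday's free partner ended at 106 mM, above the crossing, while Saturday's ended at 26.9 mM, below it, and in Saturday's flask the loss stood divided into side product at 20.9% and decomposed reagent at 38.4%. For a further flask like Sunday's but with 350 mM of partner, the crossing gives 87.2%, and that flask held 87.1% double product at the end.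

The runs are calculated for substances that don't exist, noise included.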